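## Structural features

The target, C24H14O11, has no stereocentre and is a chain of four benzene rings: ring E (a 3,5-dihydroxyphenyl group) is joined by a diaryl ether oxygen to ring A, ring A is fused through a 1,4-dioxin (ring B) to ring C, and ring C is fused through a furan to the resorcinol ring D. With dibenzofuran locants for rings C and D, oxygen stands at C1 and C2 (the two dioxin oxygens), C3 (OH), C7 and C9 (OH), and hydrogen at C4, C6 and C8. With primed locants for ring A, C1′ carries the ring E ether, C2′ and C4′ hydroxyl groups, C3′ hydrogen, C5′ the dioxin oxygen coming from C1 and C6′ the one coming from C2. As there are no stereocentres, none stand next to each other, and every selectivity question is regiochemical: the orientation of unsymmetrical ring A on the C1/C2 edge, and the distinction of the C1 oxygen from the C3 oxygen, which flank C2–O alike in any simple precursor. All seven phenols sit on electron-rich rings, ring C is a hydroquinone-type system (the C2 oxygen is para to the furan oxygen), and the free heptaol is air-sensitive, so the phenols are carried as ethers and bared only at the end. The real difficulty lies in the aryl–oxygen bonds around ring A, two of which join carbons with four ortho substituents on rings that have no native acceptor group, and in the crowded bay where the oxygens at C1 and C9 lie within hydrogen-bonding distance. The key step exploits ring D (C5a, C6, C7, C8, C9, C9a): a 1,3-dihydroxybenzene fused to the furan C5a–C9a bond is the enol form of a cyclic 1,3-diketone, so it can be closed by joining C7 to C8 from a benzofuran carrying an acetyl group at its C3 (future C9 and C8) and a CH2CO2Me arm at its C2 (future C6 and C7).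

## Logic of the disconnections

21 to 20. All seven O–H bonds are replaced by O–CH3 bonds. The free polyphenol is too easily oxidised and has too many nucleophilic oxygens to carry through any coupling, and one small ether type survives every earlier step. The gain is that all intermediates are stable ethers. The demand is a final ether cleavage that leaves the diaryl ethers, the dioxin and the furan intact.

20 to 19. The C5′–O bond to the C1 oxygen is cut, opening ring B. This is the only one of the ring A aryl–oxygen bonds that can be made intramolecularly as a six-membered ring, so it is made last. The gain is a diaryl ether with one phenol and one aryl bromide. The demand is that the C1 hydroxyl is the only phenol able to reach C5′ (the C3 oxygen must stay masked) and that ring A carries no acceptor group at that stage, so that it cannot migrate between the C1 and C2 oxygens.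

19 to 18. The O–CH3 bond at C1 is restored. The C1 and C3 oxygens come from one symmetrical starting material and must be told apart. In 18 the C1 methoxy group is the only one with two ortho substituents (the C2 aryloxy group and the ring-fusion carbon C9b, with the C9 oxygen across the bay), so it is forced out of the ring plane, while the C3 methoxy group is not. The gain is that no extra protecting group is needed. The demand is a Lewis acid that cleaves the twisted ether and spares the in-plane ones.

18 to 16 and 17. The bond between the ring E carbon and the C1′ oxygen is cut. Ring E is unhindered and symmetrical, and 17 is commercial. The demand is a coupling that tolerates the aryl bromide at C5′, hence an oxidative copper coupling and not a halide-based one.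

16 to 14. The C1′ hydroxyl is traced back to a formyl group (peracid insertion of oxygen into the aryl–CHO bond). The formyl group is both the acceptor that makes the preceding substitution possible and a latent oxygen. The demand is aryl migration, which the electron-rich ring ensures.

14 to 10 and 13. The C6′–O bond to the C2 oxygen is cut. This is the most hindered diaryl ether (four ortho substituents) and is therefore made by addition–elimination at a fluoride activated by the ortho formyl group. The gain is two fragments of similar size and a fixed orientation of ring A (fluoride next to the formyl carbon C1′, bromide at C5′). The demand is that the C2 hydroxyl is the only free phenol of 10.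

13 to 12 to 11. The C–Br and C–CHO bonds of the ring A fragment are cut in turn. Both are placed by the directing effects of the two methoxy groups, para to one and ortho to the other, away from the crowded carbon between them.

10 to 9 to 8. The C2 oxygen is re-benzylated and the ring D methyl ethers are removed. Benzyl is the one group orthogonal to methyl, so hydrogenolysis of 9 releases a single phenol. Ring D is capped as methyl ethers (not benzyl) so that they survive this hydrogenolysis and leave in the last step.

8 to 6. The C7–C8 bond is cut, opening ring D to a benzofuran with a 3-acetyl group and a 2-acetate arm. The gain is the loss of one ring and a precursor that is a simple heteroaryl keto ester. The demand is enolisation of the methyl ketone in the presence of the more acidic arm methylene.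

6 to 4 and 5, and 4 to 1 and 2. The benzyl ether is removed, then the furan is cut at the aryl–C3 bond and the O–C2 bond (benzofuran locants), giving 1 and 2. The gain is two commercial compounds. The demand is addition at the unsubstituted carbon of 1 and furan closure onto the C3 carbonyl of 2. Closure onto the acetyl carbonyl instead would put a methyl group on furan C2 and the keto ester chain on furan C3. That regioisomer maps onto the same ring D on paper, but it should not fold under methoxide: its β-keto ester is deprotonated first, which buries the ester carbonyl in an enolate, and its ring methyl group is far less acidic. It is therefore treated as a loss to be removed after step 1, not as a second entry.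

## Other disconnections considered

Alternative 1: The cut goes through the furan, at C9a–C9b and O5–C5a, so that ring D enters intact as benzene-1,3,5-triol A2 and ring C as 1. In the forward direction acid would promote attack of a ring carbon of A2 on the unsubstituted carbon of 1, and cyclodehydration of the adduct would close the furan and give 1,3-dimethoxydibenzo[b,d]furan-2,7,9-triol A1. In its favour: a single step from two commodity compounds reaches the whole dibenzofuran with its five oxygens, against three steps to 8 in the chosen plan. A2 is also a stronger carbon nucleophile than the enol of 2 and, being symmetrical, leaves no choice in the furan closure. On these two points the alternative is the better one. Against it here: A1 carries three free phenols (C2, C7, C9) with no built-in distinction, whereas the chosen plan puts a benzyl group on the C2 oxygen before ring D exists. A2 is also easily oxidised by 1 and can add twice. Comparison: on structure the two are equal, because both deliver the same ring C pattern with the same symmetrical C1/C3 methoxy pair and leave the same later task of telling these two oxygens apart. On mechanism they are equal in risk, since both rely on conjugate addition to the methoxy-deactivated quinone 1. On step economy the alternative would be better by up to three steps on the way to 10, but only if the two ring D hydroxyls of A1 can be methylated while the hindered C2 hydroxyl stays free; otherwise protecting-group work would use up the gain.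

Alternative 2: The cut removes both ring A carbon–oxygen bonds of the dioxin (C5′–O and C6′–O) at once. In the forward direction CsF would convert 2-(3,5-dimethoxyphenoxy)-3,5-dimethoxy-6-(trimethylsilyl)phenyl trifluoromethanesulfonate A5 into 3-(3,5-dimethoxyphenoxy)-4,6-dimethoxybenzyne A6. The aryne A6 would add across the two carbonyl oxygens of 3,7,9-trimethoxydibenzo[b,d]furan-1,2-dione A4 to give the heptamethyl ether A3, which is identical with 20. In its favour: it is the most convergent plan, builds ring B in one mild step without copper, and needs no formyl-to-hydroxyl oxidation. In convergence and in the number of late steps it is better than the chosen plan, and because A3 is 20 the last step is the same, so there the two are equal. Against it here: A6 is flanked by an oxygen substituent on each side and is only weakly polarised, and A4 is unsymmetrical, so two orientations of ring A are possible and only one is A3. The chosen plan fixes the orientation by sequence (fluoride beside the formyl group first, bromide second). A4 would have to come from 10 by oxidative demethylation, and because the C2 hydroxyl of 10 is para to the furan oxygen, this invites para-quinone formation with opening of the furan; ortho-quinones of such electron-rich rings are also labile. A5 carries the ring E ether, the silyl group and the triflate on one crowded ring and would itself need several steps. Comparison: better in convergence and in late-stage step economy, equal in the final deprotection, weaker in regiochemical control and in the stability of its intermediates.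

Alternative 3: The cut lies inside ring A, between the hydroxyl-bearing carbon and the ethoxy-bearing carbon, and traces ring A to a four-membered ring. In the forward direction heating rac-2,3-bis(benzyloxy)-4-[(Z)-2-ethoxyethenyl]-4-(methoxymethoxy)cyclobut-2-en-1-one A8 in toluene would open it to (3Z,5Z)-2,3-bis(benzyloxy)-6-ethoxy-4-(methoxymethoxy)hexa-1,3,5-trien-1-one A9. The dienylketene A9 would close by a 6π electrocyclisation between the ketene carbon and the ethoxy-bearing carbon and aromatise by a proton shift to 2,3-bis(benzyloxy)-6-ethoxy-4-(methoxymethoxy)phenol A7. The geometry of the ethoxyvinyl group of A8 is left open by this disconnection and is taken here as Z. In its favour: all five ring A oxygens are in place in A7, and the free hydroxyl, the benzyl pair, the methoxymethyl ether and the ethyl ether can be addressed separately. The pericyclic cascade through A9 also leaves no regiochemical choice. In the differentiation of the ring A oxygens and in mechanistic certainty it is better than the chosen plan, which places bromine and the formyl group by directing effects and brings one oxygen in late. Against it here: it solves only ring A. With every ring A oxygen already present, the dioxin would have to be closed by arylating two adjacent ring A oxygens with C1 and C2 of an electron-rich dibenzofuran, that is, by unactivated copper couplings at carbons with four ortho neighbours. The chosen plan avoids this with the formyl-activated fluoride of 13. The ethyl ether of A7 would need the same harsh final cleavage as the methyl ethers, and the dibenzofuran half is not addressed at all. Comparison: about equal in step count for the fragment (about three steps to A7 against two to 13), better in oxygen differentiation, worse overall because the hardest bonds stay open.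

Key step: step 3

Step 1
Reactants: 1 2,6-dimethoxy-1,4-benzoquinone; 2 methyl 3,5-dioxohexanoate
Product: 4 methyl 2-(3-acetyl-5-hydroxy-4,6-dimethoxy-1-benzofuran-2-yl)acetate, via hydroquinone adduct 3 (not isolated)
Conditions: ZnCl2 (1.5 equiv), MeOH, 65 °C
Reagents that add atoms: none
Why: Nenitzescu-type benzofuran annulation: ZnCl2 bound between the C1 carbonyl of 1 and a flanking methoxy oxygen activates the unsubstituted ring carbon for Michael addition of the diketone carbon C4 of 2, and hydroquinone 3 cyclodehydrates through the hydroxyl next to the new bond. Closure should favour the C3 carbonyl of the side chain, the more electrophilic ketone because of the adjacent ester and its chelation to zinc; the isomer closed onto the acetyl carbonyl should not fold in step 3 and is to be removed by chromatography here.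

Step 2
Reactants: 4 methyl 2-(3-acetyl-5-hydroxy-4,6-dimethoxy-1-benzofuran-2-yl)acetate; 5 benzyl bromide
Product: 6 methyl 2-[3-acetyl-5-(benzyloxy)-4,6-dimethoxy-1-benzofuran-2-yl]acetate
Conditions: K2CO3, acetone, 56 °C
Reagents that add atoms: benzyl bromide (5), BrCc1ccccc1
Why: Williamson ether synthesis: under K2CO3 the phenol is the site that is deprotonated and alkylated by the unhindered benzylic bromide, although it is flanked by two methoxy groups. The benzyl ether is the only group that hydrogenolysis will later remove, so it marks the C2 oxygen.

Step 3
Reactants: 6 methyl 2-[3-acetyl-5-(benzyloxy)-4,6-dimethoxy-1-benzofuran-2-yl]acetate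
Product: 8 2-(benzyloxy)-1,3-dimethoxydibenzo[b,d]furan-7,9-diol, via cyclic 1,3-diketone 7 (not isolated)
Conditions: NaOMe (4 equiv), MeOH, 65 °C, Ar; then aq. HCl
Reagents that add atoms: none
Why: Intramolecular Claisen (Dieckmann-type) condensation followed by aromatisation, the reaction type known for ortho-acylarylacetic esters giving 1,3-dihydroxyarenes and for biomimetic polyketide foldings. Methoxide deprotonates the acetate-arm methylene fastest, but that enolate has no ring-forming option (attack on the acetyl carbonyl would give a four-membered ring) and simply reverts. The methyl ketone enolate, present in equilibrium, attacks the ester carbonyl in a 6-exo-trig closure, and loss of methoxide gives diketone 7 with the new C7–C8 bond. Compound 7 is the keto tautomer of ring D and enolises at once to the resorcinol, which methoxide deprotonates; this makes the sequence irreversible and draws all enolate equilibria through the one productive channel. No stereocentre is formed. The selectivity needed is intramolecular over intermolecular condensation and C-acylation over ester cleavage: the first is secured by the two partners sitting on adjacent furan carbons, the second by anhydrous methoxide in methanol, where transesterification is degenerate. Benzyl and methyl ethers are inert to the base.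

Step 4
Reactants: 8 2-(benzyloxy)-1,3-dimethoxydibenzo[b,d]furan-7,9-diol
Product: 9 2-(benzyloxy)-1,3,7,9-tetramethoxydibenzo[b,d]furan
Conditions: Me2SO4 (excess), K2CO3, acetone, 56 °C
Reagents that add atoms: dimethyl sulfate, COS(=O)(=O)OC
Why: Williamson O-methylation of both ring D phenols; methyl is chosen because it survives hydrogenolysis, hot carbonate, peracid, copper catalysis and brief BCl3 and leaves with the other methyl ethers in step 13. The bay hydroxyl at C9 is hydrogen-bonded to the C1 methoxy oxygen and is expected to need the excess reagent and prolonged heating.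

Step 5
Reactants: 9 2-(benzyloxy)-1,3,7,9-tetramethoxydibenzo[b,d]furan
Product: 10 1,3,7,9-tetramethoxydibenzo[b,d]furan-2-ol
Conditions: H2 (1 atm), 10% Pd/C, EtOAc–MeOH, rt
Reagents that add atoms: none
Why: Hydrogenolysis of the single benzyl aryl ether on Pd/C; no halogen or other reducible group is present yet, so 10 should emerge with the C2 hydroxyl as its only free phenol.

Step 6
Reactants: 11 1-fluoro-3,5-dimethoxybenzene
Product: 12 2-fluoro-4,6-dimethoxybenzaldehyde
Conditions: POCl3, DMF, 0 → 60 °C; then ice-water
Reagents that add atoms: N,N-dimethylformamide, CN(C)C=O; water, O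
Why: Vilsmeier–Haack formylation: the chloroiminium ion should attack the carbon para to one methoxy group and ortho to the other (next to fluorine), the usual site in 5-substituted resorcinol dimethyl ethers, and not the more crowded carbon between the two methoxy groups.

Step 7
Reactants: 12 2-fluoro-4,6-dimethoxybenzaldehyde
Product: 13 3-bromo-2-fluoro-4,6-dimethoxybenzaldehyde
Conditions: NBS, MeCN, 0 °C → rt
Reagents that add atoms: N-bromosuccinimide, O=C1CCC(=O)N1Br
Why: Electrophilic aromatic bromination: the carbon between fluorine and the 4-methoxy group is para to the 6-methoxy group and less crowded than the carbon between the two methoxy groups, so bromine should enter there, by analogy with the usual course of halogenation in 6-substituted 2,4-dimethoxybenzoyl compounds.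

Step 8
Reactants: 10 1,3,7,9-tetramethoxydibenzo[b,d]furan-2-ol; 13 3-bromo-2-fluoro-4,6-dimethoxybenzaldehyde
Product: 14 3-bromo-4,6-dimethoxy-2-[(1,3,7,9-tetramethoxydibenzo[b,d]furan-2-yl)oxy]benzaldehyde
Conditions: Cs2CO3, DMF, 90 °C
Reagents that add atoms: none
Why: Nucleophilic aromatic substitution by addition–elimination: the phenoxide of 10 displaces fluoride, which is activated by the ortho formyl group and the inductive pull of the neighbouring bromine, while both methoxy groups are meta to the reacting carbon and sit on carbons that carry no charge in the Meisenheimer intermediate. The step fixes the orientation of ring A: C6′ is joined to the C2 oxygen and the bromide at C5′ is held next to the C1 oxygen.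

Step 9
Reactants: 14 3-bromo-4,6-dimethoxy-2-[(1,3,7,9-tetramethoxydibenzo[b,d]furan-2-yl)oxy]benzaldehyde
Product: 16 3-bromo-4,6-dimethoxy-2-[(1,3,7,9-tetramethoxydibenzo[b,d]furan-2-yl)oxy]phenol, via aryl formate 15 (not isolated)
Conditions: mCPBA, CH2Cl2, 0 °C → rt; aq. Na2SO3/NaHCO3 wash; then K2CO3 (cat.), MeOH, rt
Reagents that add atoms: 3-chloroperoxybenzoic acid, O=C(OO)c1cccc(Cl)c1
Why: Dakin-type Baeyer–Villiger oxidation: the aryl group, with oxygen at both ortho positions and at the para position, migrates to oxygen in the Criegee intermediate to give formate 15, which catalytic carbonate in methanol transesterifies to the phenol. Removing the formyl group also removes the acceptor that could allow a Smiles shift of ring A once the C1 phenol is freed.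

Step 10
Reactants: 16 3-bromo-4,6-dimethoxy-2-[(1,3,7,9-tetramethoxydibenzo[b,d]furan-2-yl)oxy]phenol; 17 3,5-dimethoxyphenylboronic acid
Product: 18 2-[6-bromo-2-(3,5-dimethoxyphenoxy)-3,5-dimethoxyphenoxy]-1,3,7,9-tetramethoxydibenzo[b,d]furan
Conditions: Cu(OAc)2 (30 mol %), pyridine, 4 Å MS, O2 (1 atm), CH2Cl2, rt
Reagents that add atoms: none
Why: Chan–Lam coupling: divalent copper mediates oxidative C–O bond formation between the phenol and the unhindered arylboronic acid at room temperature, conditions that leave the aryl bromide at C5′ untouched. The phenol is flanked on both sides, a situation this coupling is known to tolerate, but an excess of 17 and a long reaction time are expected to be needed.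

Step 11
Reactants: 18 2-[6-bromo-2-(3,5-dimethoxyphenoxy)-3,5-dimethoxyphenoxy]-1,3,7,9-tetramethoxydibenzo[b,d]furan
Product: 19 2-[6-bromo-2-(3,5-dimethoxyphenoxy)-3,5-dimethoxyphenoxy]-3,7,9-trimethoxydibenzo[b,d]furan-1-ol
Conditions: BCl3 (2 equiv), CH2Cl2, −78 → 0 °C; then aq. NaHCO3
Reagents that add atoms: none
Why: Lewis acid ether cleavage, relying on the known preference of BCl3 for aryl methyl ethers that have two ortho substituents and are twisted out of the ring plane: the C1 methoxy group is the only one of the eight in 18 that is flanked on both sides (C2 aryloxy group and ring-fusion carbon C9b, with the bay oxygen at C9 able to help bind boron), whereas every other methoxy group has a free ortho position and stays conjugated. Loss of the C9 methyl group alongside would be harmless, since that phenol cannot reach C5′ and is freed in step 13 anyway.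

Step 12
Reactants: 19 2-[6-bromo-2-(3,5-dimethoxyphenoxy)-3,5-dimethoxyphenoxy]-3,7,9-trimethoxydibenzo[b,d]furan-1-ol
Product: 20 hepta-O-methyl ether of the target (dioxin closed between the C1 oxygen and C5′)
Conditions: CuI (20 mol %), picolinic acid (40 mol %), K3PO4, DMSO, 100 °C
Reagents that add atoms: none
Why: Intramolecular Ullmann diaryl ether synthesis: the monovalent copper phenoxide of the C1 oxygen inserts into the C5′–Br bond held beside it and reductive elimination closes the six-membered 1,4-dioxin; picolinic acid is a ligand suited to hindered partners. Only the C1 phenol is free and ring A carries no acceptor, so neither the C3 oxygen nor a Smiles shift can change the regiochemistry.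

Step 13
Reactants: 20 hepta-O-methyl ether of the target
Product: 21 the target heptaol (CNP0256302.0)
Conditions: BBr3 (excess), CH2Cl2, −78 °C → rt; then MeOH, H2O; Ar
Reagents that add atoms: none
Why: Exhaustive aryl methyl ether cleavage with BBr3 through aryloxyboranes that are hydrolysed on work-up; the diaryl ethers, the dioxin and the furan offer bromide no alkyl carbon and should persist. The heptaol is air-sensitive and is to be handled under argon.

## Compound list

1 | 2,6-dimethoxy-1,4-benzoquinone | COC1=CC(=O)C=C(OC)C1=O | starting material
2 | methyl 3,5-dioxohexanoate | COC(=O)CC(=O)CC(C)=O | starting material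
3 | methyl 4-(3,6-dihydroxy-2,4-dimethoxyphenyl)-3,5-dioxohexanoate (hydroquinone adduct, not isolated) | COC(=O)CC(=O)C(C(C)=O)c1c(O)cc(OC)c(O)c1OC | intermediate
4 | methyl 2-(3-acetyl-5-hydroxy-4,6-dimethoxy-1-benzofuran-2-yl)acetate | COC(=O)Cc1oc2cc(OC)c(O)c(OC)c2c1C(C)=O | intermediate
5 | benzyl bromide | BrCc1ccccc1 | starting material
6 | methyl 2-[3-acetyl-5-(benzyloxy)-4,6-dimethoxy-1-benzofuran-2-yl]acetate | COC(=O)Cc1oc2cc(OC)c(OCc3ccccc3)c(OC)c2c1C(C)=O | intermediate
7 | 2-(benzyloxy)-1,3-dimethoxy-6,8-dihydrodibenzo[b,d]furan-7,9-dione (not isolated) | COc1cc2oc3CC(=O)CC(=O)c3c2c(OC)c1OCc1ccccc1 | intermediate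
8 | 2-(benzyloxy)-1,3-dimethoxydibenzo[b,d]furan-7,9-diol | COc1cc2oc3cc(O)cc(O)c3c2c(OC)c1OCc1ccccc1 | intermediate
9 | 2-(benzyloxy)-1,3,7,9-tetramethoxydibenzo[b,d]furan | COc1cc2oc3cc(OC)cc(OC)c3c2c(OC)c1OCc1ccccc1 | intermediate
10 | 1,3,7,9-tetramethoxydibenzo[b,d]furan-2-ol | COc1cc2oc3cc(OC)cc(OC)c3c2c(OC)c1O | intermediate
11 | 1-fluoro-3,5-dimethoxybenzene | COc1cc(F)cc(OC)c1 | starting material
12 | 2-fluoro-4,6-dimethoxybenzaldehyde | COc1cc(F)c(C=O)c(OC)c1 | intermediate
13 | 3-bromo-2-fluoro-4,6-dimethoxybenzaldehyde | O=Cc1c(F)c(Br)c(OC)cc1OC | intermediate
14 | 3-bromo-4,6-dimethoxy-2-[(1,3,7,9-tetramethoxydibenzo[b,d]furan-2-yl)oxy]benzaldehyde | O=Cc1c(OC)cc(OC)c(Br)c1Oc1c(OC)cc2oc3cc(OC)cc(OC)c3c2c1OC | intermediate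
15 | 3-bromo-4,6-dimethoxy-2-[(1,3,7,9-tetramethoxydibenzo[b,d]furan-2-yl)oxy]phenyl formate (not isolated) | O=COc1c(OC)cc(OC)c(Br)c1Oc1c(OC)cc2oc3cc(OC)cc(OC)c3c2c1OC | intermediate
16 | 3-bromo-4,6-dimethoxy-2-[(1,3,7,9-tetramethoxydibenzo[b,d]furan-2-yl)oxy]phenol | Oc1c(OC)cc(OC)c(Br)c1Oc1c(OC)cc2oc3cc(OC)cc(OC)c3c2c1OC | intermediate
17 | 3,5-dimethoxyphenylboronic acid | COc1cc(OC)cc(B(O)O)c1 | starting material
18 | 2-[6-bromo-2-(3,5-dimethoxyphenoxy)-3,5-dimethoxyphenoxy]-1,3,7,9-tetramethoxydibenzo[b,d]furan | COc1cc(OC)cc(Oc2c(OC)cc(OC)c(Br)c2Oc2c(OC)cc3oc4cc(OC)cc(OC)c4c3c2OC)c1 | intermediate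
19 | 2-[6-bromo-2-(3,5-dimethoxyphenoxy)-3,5-dimethoxyphenoxy]-3,7,9-trimethoxydibenzo[b,d]furan-1-ol | COc1cc(OC)cc(Oc2c(OC)cc(OC)c(Br)c2Oc2c(OC)cc3oc4cc(OC)cc(OC)c4c3c2O)c1 | intermediate
20 | hepta-O-methyl ether of the target (methyl ethers at C3, C7, C9, C2′, C4′ and on both ring E oxygens; dioxin closed C1–O–C5′ and C2–O–C6′) | COc1cc(OC)cc(Oc2c(OC)cc(OC)c3c2Oc2c(OC)cc4oc5cc(OC)cc(OC)c5c4c2O3)c1 | intermediate
21 | target heptaol CNP0256302.0 (dibenzofuran-3,7,9-triol whose C1 and C2 oxygens form a 1,4-dioxin with C5′ and C6′ of ring A; ring A carries OH at C2′ and C4′ and a 3,5-dihydroxyphenoxy group at C1′) | Oc1cc(O)cc(Oc2c(O)cc(O)c3c2Oc2c(O)cc4oc5cc(O)cc(O)c5c4c2O3)c1 | target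

## Step count and least certain steps

Total step count: 13. Longest linear sequence: 11 steps (steps 1–5 and 8–13); steps 6 and 7 make the ring A fragment 13 in a side branch.

Step 3 (key step).
- What may go wrong: the ester may be consumed without ring closure, by saponification through traces of hydroxide to an unreactive carboxylate or by intermolecular condensation through the stabilised arm enolate. The reason is that enolisation of the acetyl group, crowded by the peri methoxy group, is the slow event.
- Fallback, from 6 back to 8, replacing the hard-base ester condensation by soft enolisation and an activated acyl donor: LiOH in aqueous THF at room temperature would give 2-[3-acetyl-5-(benzyloxy)-4,6-dimethoxy-1-benzofuran-2-yl]acetic acid F1. 1H-Benzotriazole and SOCl2 (CH2Cl2, rt) would convert this into 1-{[3-acetyl-5-(benzyloxy)-4,6-dimethoxy-1-benzofuran-2-yl]acetyl}-1H-benzotriazole F2. MgBr2·OEt2 and i-Pr2NEt (CH2Cl2, rt) would then enolise the magnesium-bound methyl ketone reversibly. C-acylation of that enolate by the N-acylbenzotriazole, a known way from ketones to 1,3-diketones, would make the same C7–C8 bond, giving 7 and, after enolisation and acidic work-up, 8.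

Step 1.
- What may go wrong: furan closure onto the acetyl carbonyl instead of the C3 carbonyl (both are ketones of similar reactivity), together with sluggish conjugate addition to the methoxy-deactivated quinone. Conjugate addition through C2 of 2 instead of C4 would be less harmful, because that connectivity can still close ring D by the complementary Claisen mode.
- Fallback, from 1 back to 6, removing the ambiguity with a symmetrical partner: the same ZnCl2 annulation of 1 with commercial dimethyl 3-oxopentanedioate, which has a single ketone, would give methyl 5-hydroxy-4,6-dimethoxy-2-(2-methoxy-2-oxoethyl)-1-benzofuran-3-carboxylate F3. Benzylation with 5 would give methyl 5-(benzyloxy)-4,6-dimethoxy-2-(2-methoxy-2-oxoethyl)-1-benzofuran-3-carboxylate F4. LiOH would give 5-(benzyloxy)-2-(carboxymethyl)-4,6-dimethoxy-1-benzofuran-3-carboxylic acid F5. Ac2O would close the two carboxyl groups to the six-membered cyclic anhydride F6. Methanol opens such homophthalic-type anhydrides at the non-conjugated carbonyl and would give 5-(benzyloxy)-4,6-dimethoxy-2-(2-methoxy-2-oxoethyl)-1-benzofuran-3-carboxylic acid F7. Oxalyl chloride would give 5-(benzyloxy)-4,6-dimethoxy-2-(2-methoxy-2-oxoethyl)-1-benzofuran-3-carbonyl chloride F8. Me2CuLi (THF, −78 °C) would convert the acid chloride into the methyl ketone in the presence of the ester, rejoining the route at 6.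

Step 11.
- What may go wrong: indiscriminate ether cleavage, that is, loss of the C3 methyl group or of ring A methyl groups with or instead of the C1 methyl group, because several methoxy groups have oxygen neighbours that can chelate boron.
- Fallback, from 8 to 21, placing a directing group next to C1: 2-bromopropane and K2CO3 in DMF would give 2-(benzyloxy)-1,3-dimethoxy-7,9-di(propan-2-yloxy)dibenzo[b,d]furan F9. Hydrogenolysis would give 1,3-dimethoxy-7,9-di(propan-2-yloxy)dibenzo[b,d]furan-2-ol F10. Substitution on 13 as in step 8 would give 3-bromo-2-{[1,3-dimethoxy-7,9-di(propan-2-yloxy)dibenzo[b,d]furan-2-yl]oxy}-4,6-dimethoxybenzaldehyde F11. Peracid oxidation as in step 9 would give 3-bromo-2-{[1,3-dimethoxy-7,9-di(propan-2-yloxy)dibenzo[b,d]furan-2-yl]oxy}-4,6-dimethoxyphenyl formate F12. Methanolysis would give 3-bromo-2-{[1,3-dimethoxy-7,9-di(propan-2-yloxy)dibenzo[b,d]furan-2-yl]oxy}-4,6-dimethoxyphenol F13. Coupling with 17 as in step 10 would give 2-[6-bromo-2-(3,5-dimethoxyphenoxy)-3,5-dimethoxyphenoxy]-1,3-dimethoxy-7,9-di(propan-2-yloxy)dibenzo[b,d]furan F14. BCl3 cleaves isopropyl aryl ethers well before methyl ethers, and the aryloxyborane formed at C9 would deliver boron to the adjacent, doubly flanked C1 methoxy oxygen, giving 2-[6-bromo-2-(3,5-dimethoxyphenoxy)-3,5-dimethoxyphenoxy]-3-methoxydibenzo[b,d]furan-1,7,9-triol F15. Copper-catalysed closure as in step 12, in which only the C1 oxygen can reach C5′, would give the pentamethyl ether of the target with free hydroxyl groups at C7 and C9 F16. BBr3 as in step 13 would give 21.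

Step 8.
- What may go wrong: slow substitution, because the phenoxide is flanked by two methoxy groups and the formyl acceptor is weakened by its ortho and para methoxy groups, while the aldehyde degrades under more forcing basic conditions.
- Fallback, from 13 back to 14, with a more robust acceptor: hydroxylamine hydrochloride in hot formic acid would convert 13 into 3-bromo-2-fluoro-4,6-dimethoxybenzonitrile F17. This tolerates Cs2CO3 in DMSO at 120 °C and would give with 10 the ether 3-bromo-4,6-dimethoxy-2-[(1,3,7,9-tetramethoxydibenzo[b,d]furan-2-yl)oxy]benzonitrile F18. DIBAL-H (CH2Cl2, −78 °C) followed by acidic work-up would reduce the nitrile to the aldehyde and rejoin the route at 14.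

Step 10.
- What may go wrong: low conversion, because the phenol is flanked on both sides, with protodeboronation or homocoupling of 17 and oxidation of the electron-rich phenol under copper and oxygen as competing processes.
- Fallback, from 16 back to 18: a redox-neutral Ullmann coupling of 16 with commercial 1-iodo-3,5-dimethoxybenzene (CuI, picolinic acid, K3PO4, DMSO, 80 °C). It relies on faster insertion of monovalent copper into the unhindered iodide than into the doubly flanked bromide. It makes no new compound, hence the entry F0.

## Further compounds

F1 | step 3 | 2-[3-acetyl-5-(benzyloxy)-4,6-dimethoxy-1-benzofuran-2-yl]acetic acid | OC(=O)Cc1oc2cc(OC)c(OCc3ccccc3)c(OC)c2c1C(C)=O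
F2 | step 3 | 1-{[3-acetyl-5-(benzyloxy)-4,6-dimethoxy-1-benzofuran-2-yl]acetyl}-1H-benzotriazole | CC(=O)c1c(CC(=O)n2nnc3ccccc32)oc2cc(OC)c(OCc3ccccc3)c(OC)c12
F3 | step 1 | methyl 5-hydroxy-4,6-dimethoxy-2-(2-methoxy-2-oxoethyl)-1-benzofuran-3-carboxylate | COC(=O)Cc1oc2cc(OC)c(O)c(OC)c2c1C(=O)OC
F4 | step 1 | methyl 5-(benzyloxy)-4,6-dimethoxy-2-(2-methoxy-2-oxoethyl)-1-benzofuran-3-carboxylate | COC(=O)Cc1oc2cc(OC)c(OCc3ccccc3)c(OC)c2c1C(=O)OC
F5 | step 1 | 5-(benzyloxy)-2-(carboxymethyl)-4,6-dimethoxy-1-benzofuran-3-carboxylic acid | OC(=O)Cc1oc2cc(OC)c(OCc3ccccc3)c(OC)c2c1C(O)=O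
F6 | step 1 | cyclic anhydride of F5 (six-membered, between the ring carboxyl group and the acetic acid arm) | COc1cc2oc3CC(=O)OC(=O)c3c2c(OC)c1OCc1ccccc1
F7 | step 1 | 5-(benzyloxy)-4,6-dimethoxy-2-(2-methoxy-2-oxoethyl)-1-benzofuran-3-carboxylic acid | COC(=O)Cc1oc2cc(OC)c(OCc3ccccc3)c(OC)c2c1C(O)=O
F8 | step 1 | 5-(benzyloxy)-4,6-dimethoxy-2-(2-methoxy-2-oxoethyl)-1-benzofuran-3-carbonyl chloride | COC(=O)Cc1oc2cc(OC)c(OCc3ccccc3)c(OC)c2c1C(Cl)=O
F9 | step 11 | 2-(benzyloxy)-1,3-dimethoxy-7,9-di(propan-2-yloxy)dibenzo[b,d]furan | COc1cc2oc3cc(OC(C)C)cc(OC(C)C)c3c2c(OC)c1OCc1ccccc1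
F10 | step 11 | 1,3-dimethoxy-7,9-di(propan-2-yloxy)dibenzo[b,d]furan-2-ol | COc1cc2oc3cc(OC(C)C)cc(OC(C)C)c3c2c(OC)c1O
F11 | step 11 | 3-bromo-2-{[1,3-dimethoxy-7,9-di(propan-2-yloxy)dibenzo[b,d]furan-2-yl]oxy}-4,6-dimethoxybenzaldehyde | O=Cc1c(OC)cc(OC)c(Br)c1Oc1c(OC)cc2oc3cc(OC(C)C)cc(OC(C)C)c3c2c1OC
F12 | step 11 | 3-bromo-2-{[1,3-dimethoxy-7,9-di(propan-2-yloxy)dibenzo[b,d]furan-2-yl]oxy}-4,6-dimethoxyphenyl formate | O=COc1c(OC)cc(OC)c(Br)c1Oc1c(OC)cc2oc3cc(OC(C)C)cc(OC(C)C)c3c2c1OC
F13 | step 11 | 3-bromo-2-{[1,3-dimethoxy-7,9-di(propan-2-yloxy)dibenzo[b,d]furan-2-yl]oxy}-4,6-dimethoxyphenol | Oc1c(OC)cc(OC)c(Br)c1Oc1c(OC)cc2oc3cc(OC(C)C)cc(OC(C)C)c3c2c1OC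
F14 | step 11 | 2-[6-bromo-2-(3,5-dimethoxyphenoxy)-3,5-dimethoxyphenoxy]-1,3-dimethoxy-7,9-di(propan-2-yloxy)dibenzo[b,d]furan | COc1cc(OC)cc(Oc2c(OC)cc(OC)c(Br)c2Oc2c(OC)cc3oc4cc(OC(C)C)cc(OC(C)C)c4c3c2OC)c1
F15 | step 11 | 2-[6-bromo-2-(3,5-dimethoxyphenoxy)-3,5-dimethoxyphenoxy]-3-methoxydibenzo[b,d]furan-1,7,9-triol | COc1cc(OC)cc(Oc2c(OC)cc(OC)c(Br)c2Oc2c(OC)cc3oc4cc(O)cc(O)c4c3c2O)c1
F16 | step 11 | pentamethyl ether of the target with free hydroxyl groups at C7 and C9 | COc1cc(OC)cc(Oc2c(OC)cc(OC)c3c2Oc2c(OC)cc4oc5cc(O)cc(O)c5c4c2O3)c1
F17 | step 8 | 3-bromo-2-fluoro-4,6-dimethoxybenzonitrile | N#Cc1c(F)c(Br)c(OC)cc1OC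
F18 | step 8 | 3-bromo-4,6-dimethoxy-2-[(1,3,7,9-tetramethoxydibenzo[b,d]furan-2-yl)oxy]benzonitrile | N#Cc1c(OC)cc(OC)c(Br)c1Oc1c(OC)cc2oc3cc(OC)cc(OC)c3c2c1OC
F0 | step 10 | none | none
A1 | alternative 1 | 1,3-dimethoxydibenzo[b,d]furan-2,7,9-triol | COc1cc2oc3cc(O)cc(O)c3c2c(OC)c1O
A2 | alternative 1 | benzene-1,3,5-triol | Oc1cc(O)cc(O)c1
A3 | alternative 2 | hepta-O-methyl ether of the target (identical with 20) | COc1cc(OC)cc(Oc2c(OC)cc(OC)c3c2Oc2c(OC)cc4oc5cc(OC)cc(OC)c5c4c2O3)c1
A4 | alternative 2 | 3,7,9-trimethoxydibenzo[b,d]furan-1,2-dione | COC1=Cc2oc3cc(OC)cc(OC)c3c2C(=O)C1=O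
A5 | alternative 2 | 2-(3,5-dimethoxyphenoxy)-3,5-dimethoxy-6-(trimethylsilyl)phenyl trifluoromethanesulfonate | COc1cc(OC)cc(Oc2c(OC)cc(OC)c([Si](C)(C)C)c2OS(=O)(=O)C(F)(F)F)c1
A6 | alternative 2 | 3-(3,5-dimethoxyphenoxy)-4,6-dimethoxybenzyne (1,2-didehydrobenzene, not isolable) | COC1=CC(OC)=C(Oc2cc(OC)cc(OC)c2)C#C1
A7 | alternative 3 | 2,3-bis(benzyloxy)-6-ethoxy-4-(methoxymethoxy)phenol | CCOc1cc(OCOC)c(OCc2ccccc2)c(OCc2ccccc2)c1O
A8 | alternative 3 | rac-2,3-bis(benzyloxy)-4-[(Z)-2-ethoxyethenyl]-4-(methoxymethoxy)cyclobut-2-en-1-one | CCO/C=C\C1(OCOC)C(OCc2ccccc2)=C(OCc2ccccc2)C1=O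
A9 | alternative 3 | (3Z,5Z)-2,3-bis(benzyloxy)-6-ethoxy-4-(methoxymethoxy)hexa-1,3,5-trien-1-one (dienylketene, not isolable) | CCO/C=C\C(OCOC)=C(OCc1ccccc1)/C(OCc1ccccc1)=C=O
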